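**Plan**

- Retrosynthesis: the three methoxymethyl (MOM) ethers are removed last. Ring C is then cut at O1–C8a and C4–C4a, which frees ring A as 3,5-bis(methoxymethoxy)benzyne and leaves an (S)-3-aryl-3-silyloxy-N-methoxy-N-methylpropanamide (O1–C2–C3–C4) on ring B. This chain is cut at C2–C3 (crossed Claisen condensation, then ketone reduction), and the dimethylpyran ring fused to ring B is cut by a propargyl ether Claisen route back to methyl 2,4-dihydroxybenzoate.
- Enabling feature: the two new bonds end on the adjacent ring A carbons C8a and C4a, and the oxygen on C5 flanks C4a. Ring A is therefore a polarized aryne that takes the C2 alkoxide at C8a and leaves its carbanion at C4a, six atoms from the C4 acyl carbon.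
- Forward order: chromene on ring B (steps 1–3), C2–C3 bond and C2 stereocenter (steps 4–6), aryne precursor (steps 7–9), ring C and the union with ring A in one operation (step 10), deprotection (step 11).
- Stereochemistry: the only stereocenter, C2 (S), comes from Noyori transfer hydrogenation of the aryl ketone in step 5. Its C–O bond is not broken afterwards, and C4 stays masked as a tetrahedral adduct under the basic conditions of step 10.

Key step: step 10

Remark: flavanone numbering (O1, C2, C3, C4, C4a, C5–C8, C8a; primed locants for ring B) is used for the target and its precursors; compounds 1, 3, 7 and 12 are taken as commercial.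

**Route**

Step 1
Reactants: 1 methyl 2,4-dihydroxybenzoate
Product: 2 methyl 2-hydroxy-4-(methoxymethoxy)benzoate
Conditions: MOMCl (1.1 equiv), K2CO3 (1.5 equiv), acetone, 0 °C → rt
Reagents that add atoms: chloromethyl methyl ether (MOMCl), COCCl
Why: Williamson-type O-alkylation in which the free and more acidic 4-OH should react, while the 2-OH is held in a hydrogen bond to the ester carbonyl.

Step 2
Reactants: 2 methyl 2-hydroxy-4-(methoxymethoxy)benzoate; 3 3-chloro-3-methylbut-1-yne (2.5 equiv)
Product: 4 methyl 4-(methoxymethoxy)-2-[(2-methylbut-3-yn-2-yl)oxy]benzoate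
Conditions: K2CO3, KI (cat.), CuI (cat.), DMF, 65 °C
Reagents that add atoms: none
Why: copper-assisted O-propargylation of the phenoxide by a tertiary propargylic chloride (substitution through the copper acetylide-derived zwitterion), the standard entry to aryl 1,1-dimethylpropargyl ethers.

Step 3
Reactants: 4 methyl 4-(methoxymethoxy)-2-[(2-methylbut-3-yn-2-yl)oxy]benzoate
Product: 6 methyl 5-(methoxymethoxy)-2,2-dimethyl-2H-chromene-8-carboxylate, via allenylphenol 5 (not isolated)
Conditions: PhNEt2, 190 °C
Reagents that add atoms: none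
Why: aromatic propargyl Claisen rearrangement to the only free ortho carbon (between the two oxygens) gives allenylphenol 5, and a 1,5-hydrogen shift followed by oxa-6π electrocyclization should close the dimethylpyran ring on the oxygen ortho to the ester.

Step 4
Reactants: 6 methyl 5-(methoxymethoxy)-2,2-dimethyl-2H-chromene-8-carboxylate; 7 N-methoxy-N-methylacetamide (2.5 equiv)
Product: 9 3-[5-(methoxymethoxy)-2,2-dimethyl-2H-chromen-8-yl]-N-methoxy-N-methyl-3-oxopropanamide, via lithium enolate 8 (not isolated)
Conditions: LiN(i-Pr)2 (2.6 equiv), THF, –78 °C; then 6, –78 → –20 °C; aq NH4Cl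
Reagents that add atoms: none
Why: crossed Claisen condensation of an amide enolate with a non-enolizable aryl ester, in which the second equivalent of enolate turns the product into its enolate and so prevents a second addition.

Step 5
Reactants: 9 3-[5-(methoxymethoxy)-2,2-dimethyl-2H-chromen-8-yl]-N-methoxy-N-methyl-3-oxopropanamide
Product: 10 (3S)-3-hydroxy-3-[5-(methoxymethoxy)-2,2-dimethyl-2H-chromen-8-yl]-N-methoxy-N-methylpropanamide
Conditions: RuCl[(S,S)-TsDPEN](p-cymene) (1 mol %), HCO2H/Et3N (5:2), EtOAc, 35 °C
Reagents that add atoms: none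
Why: Noyori asymmetric transfer hydrogenation of an aryl ketone, in which the (S,S)-TsDPEN ruthenium hydride should deliver hydride to the Re face through the six-membered transition state with the aryl group under the p-cymene ligand (CH/π contact), setting (S) at the future C2 without touching the chromene alkene or the amide.

Step 6
Reactants: 10 (3S)-3-hydroxy-3-[5-(methoxymethoxy)-2,2-dimethyl-2H-chromen-8-yl]-N-methoxy-N-methylpropanamide
Product: 11 (3S)-3-[5-(methoxymethoxy)-2,2-dimethyl-2H-chromen-8-yl]-N-methoxy-N-methyl-3-[(trimethylsilyl)oxy]propanamide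
Conditions: 1-(trimethylsilyl)imidazole (1.3 equiv), CH2Cl2, rt; non-aqueous work-up
Reagents that add atoms: 1-(trimethylsilyl)imidazole, C[Si](C)(C)n1ccnc1
Why: O-silylation of the secondary alcohol removes the only O–H proton, so that fluoride in step 10 can liberate the alkoxide in a medium that contains no proton source.

Step 7
Reactants: 12 phloroglucinol
Product: 13 3,5-bis(methoxymethoxy)phenol
Conditions: MOMCl (2.0 equiv), i-Pr2NEt (2.2 equiv), DMF, 0 °C → rt; chromatographic separation
Reagents that add atoms: chloromethyl methyl ether (MOMCl), COCCl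
Why: statistical Williamson-type protection of a threefold symmetric triphenol, from which the bis-ether should be separable from the mono- and tris-ethers.

Step 8
Reactants: 13 3,5-bis(methoxymethoxy)phenol
Product: 14 2-bromo-3,5-bis(methoxymethoxy)phenol
Conditions: NBS (1.0 equiv), CH2Cl2, –78 → 0 °C
Reagents that add atoms: N-bromosuccinimide (NBS), O=C1CCC(=O)N1Br
Why: electrophilic aromatic bromination of a phenol, which should favour the two equivalent positions ortho to the free hydroxyl over the single position flanked by both MOM ethers.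

Step 9
Reactants: 14 2-bromo-3,5-bis(methoxymethoxy)phenol
Product: 17 3,5-bis(methoxymethoxy)-2-(trimethylsilyl)phenyl trifluoromethanesulfonate, via aryl silyl ether 15 (not isolated), via lithium silylphenolate 16 (not isolated)
Conditions: (Me3Si)2NH, THF, 65 °C, then evaporation; n-BuLi, THF, –100 → –78 °C; Tf2O, –100 → –78 °C
Reagents that add atoms: hexamethyldisilazane, C[Si](C)(C)N[Si](C)(C)C; trifluoromethanesulfonic anhydride (Tf2O), O=S(=O)(OS(=O)(=O)C(F)(F)F)C(F)(F)F
Why: O-silylation, bromine–lithium exchange, anionic 1,3 O→C silyl shift (retro-Brook rearrangement) and O-triflation of the resulting phenolate, the standard sequence to ortho-silylaryl triflate aryne precursors.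

Step 10
Reactants: 11 (3S)-3-[5-(methoxymethoxy)-2,2-dimethyl-2H-chromen-8-yl]-N-methoxy-N-methyl-3-[(trimethylsilyl)oxy]propanamide; 17 3,5-bis(methoxymethoxy)-2-(trimethylsilyl)phenyl trifluoromethanesulfonate (1.5 equiv, added slowly)
Product: 22 (2S)-5,7-bis(methoxymethoxy)-2-[5-(methoxymethoxy)-2,2-dimethyl-2H-chromen-8-yl]-2,3-dihydro-4H-chromen-4-one, via cesium alkoxide 18 (not isolated), via aryne 19 (not isolated), via aryl cesium 20 (not isolated), via hemiaminal cesium alkoxide 21 (not isolated)
Conditions: CsF (4 equiv), 18-crown-6 (0.2 equiv), THF, 0 °C → rt; then AcOH, 0 °C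
Reagents that add atoms: none
Why: Proposed new method: fluoride removes both trimethylsilyl groups, so that the cesium alkoxide 18 and the aryne 19 meet in a proton-free medium; the alkoxide oxygen adds to the aryne carbon meta to the neighbouring OMOM group, and the aryl anion 20 that appears next to that OMOM group attacks the N-methoxy-N-methylamide carbonyl to give the hemiaminal alkoxide 21, which collapses to the C4 ketone only on the acetic acid quench. The closest known reaction types are the aryne annulation of methyl salicylates to xanthones and of methyl anthranilates to acridones; what is new is an aliphatic secondary alkoxide as the nucleophile together with an open-chain amide as the internal acyl acceptor. Ring C closes in the 6-exo-trig mode (aryl carbanion onto the amide C=O), directly after the intermolecular O-arylation that joins O1 to C8a. No stereocenter is created: C2 keeps the (S) configuration from step 5 because none of its bonds is broken, and the hemiaminal carbon of 21 ends as the trigonal C4. The step needs regioselectivity, secured by the inductive distortion of the aryne by the oxygen on the future C5 (nucleophile to the future C8a, carbanion at the future C4a), and it needs acylation to outrun protonation of 20, secured by the silyl ether, the aprotic solvent and the six-membered transition state. It also needs C2 to survive base, secured because the enolizable C4 ketone, which could open ring C by retro-oxa-Michael reaction, does not exist until the quench.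

Step 11
Reactants: 22 (2S)-5,7-bis(methoxymethoxy)-2-[5-(methoxymethoxy)-2,2-dimethyl-2H-chromen-8-yl]-2,3-dihydro-4H-chromen-4-one
Product: 23 Sanggenone H, (2S)-5,7-dihydroxy-2-(5-hydroxy-2,2-dimethyl-2H-chromen-8-yl)-2,3-dihydro-4H-chromen-4-one
Conditions: 3 M aq HCl, MeOH, 40 °C, stopped at full conversion
Reagents that add atoms: none
Why: acid-catalysed acetal methanolysis should remove all three MOM ethers (the C5 ether fastest, next to the carbonyl) under conditions free of base, which is what opens ring C, and short enough to spare the 2,2-dimethylchromene.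

**Compound list**

1 | methyl 2,4-dihydroxybenzoate | COC(=O)c1ccc(O)cc1O | starting material
2 | methyl 2-hydroxy-4-(methoxymethoxy)benzoate | COCOc1ccc(C(=O)OC)c(O)c1 | intermediate
3 | 3-chloro-3-methylbut-1-yne | C#CC(C)(C)Cl | starting material
4 | methyl 4-(methoxymethoxy)-2-[(2-methylbut-3-yn-2-yl)oxy]benzoate | COCOc1ccc(C(=O)OC)c(OC(C)(C)C#C)c1 | intermediate
5 | methyl 2-hydroxy-4-(methoxymethoxy)-3-(3-methylbuta-1,2-dien-1-yl)benzoate (allenylphenol, not isolated) | COCOc1ccc(C(=O)OC)c(O)c1C=C=C(C)C | intermediate
6 | methyl 5-(methoxymethoxy)-2,2-dimethyl-2H-chromene-8-carboxylate | COCOc1ccc(C(=O)OC)c2OC(C)(C)C=Cc12 | intermediate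
7 | N-methoxy-N-methylacetamide | CC(=O)N(C)OC | starting material
8 | lithium 1-[methoxy(methyl)amino]ethen-1-olate (lithium enolate of 7, not isolated) | [Li+].C=C([O-])N(C)OC | intermediate
9 | 3-[5-(methoxymethoxy)-2,2-dimethyl-2H-chromen-8-yl]-N-methoxy-N-methyl-3-oxopropanamide | CON(C)C(=O)CC(=O)c1ccc(OCOC)c2C=CC(C)(C)Oc12 | intermediate
10 | (3S)-3-hydroxy-3-[5-(methoxymethoxy)-2,2-dimethyl-2H-chromen-8-yl]-N-methoxy-N-methylpropanamide | CON(C)C(=O)C[C@H](O)c1ccc(OCOC)c2C=CC(C)(C)Oc12 | intermediate
11 | (3S)-3-[5-(methoxymethoxy)-2,2-dimethyl-2H-chromen-8-yl]-N-methoxy-N-methyl-3-[(trimethylsilyl)oxy]propanamide | CON(C)C(=O)C[C@H](O[Si](C)(C)C)c1ccc(OCOC)c2C=CC(C)(C)Oc12 | intermediate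
12 | phloroglucinol (benzene-1,3,5-triol) | Oc1cc(O)cc(O)c1 | starting material
13 | 3,5-bis(methoxymethoxy)phenol | COCOc1cc(O)cc(OCOC)c1 | intermediate
14 | 2-bromo-3,5-bis(methoxymethoxy)phenol | COCOc1cc(O)c(Br)c(OCOC)c1 | intermediate
15 | [2-bromo-3,5-bis(methoxymethoxy)phenoxy]trimethylsilane (not isolated) | COCOc1cc(O[Si](C)(C)C)c(Br)c(OCOC)c1 | intermediate
16 | lithium 3,5-bis(methoxymethoxy)-2-(trimethylsilyl)phenolate (not isolated) | [Li+].COCOc1cc([O-])c([Si](C)(C)C)c(OCOC)c1 | intermediate
17 | 3,5-bis(methoxymethoxy)-2-(trimethylsilyl)phenyl trifluoromethanesulfonate | COCOc1cc(OS(=O)(=O)C(F)(F)F)c([Si](C)(C)C)c(OCOC)c1 | intermediate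
18 | cesium (1S)-3-[methoxy(methyl)amino]-1-[5-(methoxymethoxy)-2,2-dimethyl-2H-chromen-8-yl]-3-oxopropan-1-olate (not isolated) | [Cs+].CON(C)C(=O)C[C@H]([O-])c1ccc(OCOC)c2C=CC(C)(C)Oc12 | intermediate
19 | 3,5-bis(methoxymethoxy)benzyne, 1,2-didehydro-3,5-bis(methoxymethoxy)benzene (not isolated) | C1#CC(OCOC)=CC(OCOC)=C1 | intermediate
20 | cesium 2-{[(1S)-3-[methoxy(methyl)amino]-1-[5-(methoxymethoxy)-2,2-dimethyl-2H-chromen-8-yl]-3-oxopropyl]oxy}-4,6-bis(methoxymethoxy)benzen-1-ide (not isolated) | [Cs+].CON(C)C(=O)C[C@H](Oc1cc(OCOC)cc(OCOC)[c-]1)c1ccc(OCOC)c2C=CC(C)(C)Oc12 | intermediate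
21 | cesium (2S)-4-[methoxy(methyl)amino]-5,7-bis(methoxymethoxy)-2-[5-(methoxymethoxy)-2,2-dimethyl-2H-chromen-8-yl]-3,4-dihydro-2H-chromen-4-olate (C4 undefined, not isolated) | [Cs+].COCOc1ccc([C@@H]2CC([O-])(N(C)OC)c3c(OCOC)cc(OCOC)cc3O2)c2OC(C)(C)C=Cc12 | intermediate
22 | (2S)-5,7-bis(methoxymethoxy)-2-[5-(methoxymethoxy)-2,2-dimethyl-2H-chromen-8-yl]-2,3-dihydro-4H-chromen-4-one | COCOc1ccc([C@@H]2CC(=O)c3c(OCOC)cc(OCOC)cc3O2)c2OC(C)(C)C=Cc12 | intermediate
23 | Sanggenone H, (2S)-5,7-dihydroxy-2-(5-hydroxy-2,2-dimethyl-2H-chromen-8-yl)-2,3-dihydro-4H-chromen-4-one | CC1(C)C=Cc2c(O)ccc([C@@H]3CC(=O)c4c(O)cc(O)cc4O3)c2O1 | target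

**Count and risks**

Total step count: 11. Longest linear sequence: 8 steps (steps 1–6, 10 and 11); steps 7–9 form the second branch.

Steps most likely to fail:

1. Step 10 (proposed new method). The aryl anion may take a proton (from C3–H of the chain or from the medium) instead of closing ring C, after which the aryloxide is lost by β-elimination. The free alkoxide may also fragment by retro-aldol cleavage, or the tetrahedral adduct may collapse early and expose C2 to base. The fallback sets out from 9 (with 14 from step 8) and comes back to the route at 22, using only known reaction types. Transfer hydrogenation of 9 with the enantiomeric catalyst RuCl[(R,R)-TsDPEN](p-cymene) should give (3R)-3-hydroxy-3-[5-(methoxymethoxy)-2,2-dimethyl-2H-chromen-8-yl]-N-methoxy-N-methylpropanamide F1. Mitsunobu etherification of F1 with bromophenol 14 (PPh3, diisopropyl azodicarboxylate, toluene, 0 °C) should proceed with inversion to (3S)-3-[2-bromo-3,5-bis(methoxymethoxy)phenoxy]-3-[5-(methoxymethoxy)-2,2-dimethyl-2H-chromen-8-yl]-N-methoxy-N-methylpropanamide F2. Bromine–lithium exchange (n-BuLi, THF, –100 °C) and Parham cyclization of the aryllithium onto the N-methoxy-N-methylamide, followed by a mild acidic quench, should then give 22.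

2. Step 11. Acid may ionize the C2–O1 bond (the benzylic cation is stabilized by the 2'- and 4'-oxygens), so that ring C opens and the configuration at C2 is lost; acid may also add to the chromene double bond. The fallback sets out from 22 and comes back at 23 by a non-protic exchange of the protecting groups. Treatment of 22 with Me3SiOTf and 2,2'-bipyridyl in CH2Cl2 at 0 °C, which converts aryl MOM ethers into aryl silyl ethers, should give (2S)-5,7-bis[(trimethylsilyl)oxy]-2-{2,2-dimethyl-5-[(trimethylsilyl)oxy]-2H-chromen-8-yl}-2,3-dihydro-4H-chromen-4-one F3. Hydrolysis of F3 with water at neutral pH and rt should give 23.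

3. Step 4. Addition of the amide enolate to the electron-rich, ortho-substituted ester may be slow, and the enolate may decay on warming before it has reacted. The fallback sets out from 6 and comes back at 9. Saponification of 6 (LiOH, THF/MeOH/H2O, then pH 4) should give 5-(methoxymethoxy)-2,2-dimethyl-2H-chromene-8-carboxylic acid F4. Coupling of F4 with Meldrum's acid (1-ethyl-3-[3-(dimethylamino)propyl]carbodiimide, 4-(dimethylamino)pyridine, CH2Cl2) should give the acyl Meldrum's acid 5-{hydroxy[5-(methoxymethoxy)-2,2-dimethyl-2H-chromen-8-yl]methylidene}-2,2-dimethyl-1,3-dioxane-4,6-dione F5. Heating F5 with N,O-dimethylhydroxylamine hydrochloride and Et3N in MeCN at 70 °C (aminolysis with loss of acetone and CO2) should give 9.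

**Further compounds**

F1 | step 10 | (3R)-3-hydroxy-3-[5-(methoxymethoxy)-2,2-dimethyl-2H-chromen-8-yl]-N-methoxy-N-methylpropanamide | CON(C)C(=O)C[C@@H](O)c1ccc(OCOC)c2C=CC(C)(C)Oc12
F2 | step 10 | (3S)-3-[2-bromo-3,5-bis(methoxymethoxy)phenoxy]-3-[5-(methoxymethoxy)-2,2-dimethyl-2H-chromen-8-yl]-N-methoxy-N-methylpropanamide | CON(C)C(=O)C[C@H](Oc1cc(OCOC)cc(OCOC)c1Br)c1ccc(OCOC)c2C=CC(C)(C)Oc12
F3 | step 11 | (2S)-5,7-bis[(trimethylsilyl)oxy]-2-{2,2-dimethyl-5-[(trimethylsilyl)oxy]-2H-chromen-8-yl}-2,3-dihydro-4H-chromen-4-one | CC1(C)C=Cc2c(O[Si](C)(C)C)ccc([C@@H]3CC(=O)c4c(O[Si](C)(C)C)cc(O[Si](C)(C)C)cc4O3)c2O1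
F4 | step 4 | 5-(methoxymethoxy)-2,2-dimethyl-2H-chromene-8-carboxylic acid | COCOc1ccc(C(=O)O)c2OC(C)(C)C=Cc12
F5 | step 4 | 5-{hydroxy[5-(methoxymethoxy)-2,2-dimethyl-2H-chromen-8-yl]methylidene}-2,2-dimethyl-1,3-dioxane-4,6-dione | COCOc1ccc(C(O)=C2C(=O)OC(C)(C)OC2=O)c2OC(C)(C)C=Cc12
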